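The readings are simulated with constants of no real substance, and the scatter is random.

The 5 questions below came down, for me, to one rate: how fast this flask made what the readings did not show, set against Z.

common to all: X 0.50 mM; L 1.05 equiv (in portions, 4)

| run | remark | time |
|---|---|---|
| delta | the very flask that is asked about, followed so far; portions every 1.5 s |  |
| flask | the portions of L follow each other after 1.5 s, the first at the start | 15 min |

delta run (percent of the X charged)

| time / min | X / % | D / % | Z / % |
|---|---|---|---|
| 0.667 | 23.4 | 4.3 | 37.1 |
| 1.33 | 8.0 | 5.6 | 49.5 |
| 2.00 | 2.1 | 5.4 | 49.8 |
| 2.50 | 0.6 | 7.7 | 51.9 |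
| 3.00 | 0.8 | 6.4 | 52.9 |

(each reading ± 1 percentage point)

- why nothing more happens at 15 min, or that something still does (L has run out first / all of X has reacted / forward and back rates have come level / it is still moving)
- how much of the X has reacted by 15 min
- how much D there is at 15 min, in percent of the X charged
- how much Z there is at 15 min, in percent of the X charged
- how much J there is at 15 min, in percent of the X charged

- the earlier runs were read with a standard deviation of 1 percentage point
- the reaction counts as stopped when no species that holds the X changes by six tenths of a point or more over the second half of the time

X read 0.8% at 3.00 min, within the scatter of zero, so I took its reaction as complete by 15 min. At that reading X, D and Z left 39.9% unaccounted for, which I counted as J. I assumed that J and D each take one L and that Z takes none. L in this flask then fell from 0.525 mM to 0.294 mM, or 55.9% of its charge. If the rate of J against that of Z goes with L, that ratio slowed by the same factor. I replaced the falling L by its mean, 0.409 mM. The read ratio of J to Z, 0.754, then gave b = 1.84 mM⁻¹: J formed per Z formed per mM of L present, a selectivity factor. So J ran at 0.966 of Z's rate at the start and 0.541 at the end. The logarithmic mean, which belongs to an exponential fall of L, differs by 2.73%, so the mean cost me little.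

The forecast gave all of X has reacted, 100% reacted, D 6.5%, Z 53% and J 40.5%, holding that “The selectivities look constant”. The flask gave all of X has reacted, 100% reacted, D 6.50%, Z 52.8% and J 36.8%, with 57% of L left.

    X ⇌ Q (K = 0.340, k = 0.0220 s⁻¹)
    X + L → J (k = 34.0 M⁻¹ s⁻¹)
    L + Q → D (k = 510 M⁻¹ s⁻¹)
    X + D → G (k = 37.0 M⁻¹ s⁻¹)
    Q → Z (k = 1.20 s⁻¹)

My unseen share also held G, 3.86%; with the flask's own J, Z and L left, b comes to 1.69 mM⁻¹. The step from Q to Z spends no L, and the run without it shows its weight: D goes from 6.50% to 38.1%. In the neighbour flask charged with 0.12 mM of X at the same equivalents, L starts at 0.126 mM; at that L, b puts J at 18.8% of the X, which brings the mean L to 0.115 mM, so b gives a J to Z ratio over the run of 0.212. That flask gave J 14.9% and Z 81.0%, a ratio of 0.184, with 82% of L left.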